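**Strategy.** The route rests on cutting the benzene ring (ring A) of the isochromanone through C7–C8 and C5–C6. A 3-alkylcyclobutenone that already carries the whole side chain, with both carbinol stereocentres as silyl ethers, is heated with methoxyethyne. Strain-driven opening to a vinylketene, ketene–alkyne cycloaddition and electrocyclic closure then assemble ring A in one operation. The step exploits the meta pattern of ring A, free C8–OH and C6–OMe flanking C7–H: the ketene carbonyl becomes the phenol and the ynol ether brings the methyl ether, so the two oxygens arrive differentiated. Carboxylation at C8a and lactonisation through the C3 oxygen finish the target.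

Key step: step 10

Remark: atom labels C1–C8a are those of the isochromanone ring of the target and are used for the same atoms in earlier compounds; the side-chain carbinol is C6′; TBS = tert-butyldimethylsilyl.
Assumption: the sense of induction in step 5 follows the accepted transition-state model for phosphoric-acid-catalysed boronate additions ((R)-catalyst to the Re face, hence (S)-catalyst for the Si face needed here); the configuration of 10 should be confirmed by Mosher ester analysis and the antipodal catalyst used if it proves reversed.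

Step 1
Reactants: 1 (S)-oct-1-yn-3-ol
Product: 2 (S)-tert-butyldimethyl(oct-1-yn-3-yloxy)silane
Conditions: TBSCl, imidazole, DMF, 0 °C to rt
Reagents that add atoms: tert-butyldimethylsilyl chloride (TBSCl), CC(C)(C)[Si](C)(C)Cl
Why: Imidazole-promoted O-silylation of the secondary propargylic alcohol is routine, does not touch the C–O bond, and so carries the (S) centre (C6′ of the target) through unchanged while masking the hydroxyl for the acetylide chemistry.

Step 2
Reactants: 2 (S)-tert-butyldimethyl(oct-1-yn-3-yloxy)silane; 3 benzyl 4-bromobutyl ether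
Product: 5 (S)-1-(benzyloxy)-7-(tert-butyldimethylsilyloxy)dodec-5-yne, via lithium acetylide 4 (not isolated)
Conditions: n-BuLi, THF, −78 °C; then 3, DMPU, −78 °C to rt
Reagents that add atoms: none
Why: Deprotonation of the terminal alkyne and SN2 alkylation of the lithium acetylide with a primary bromide in the presence of DMPU (acetylide alkylation) adds the four carbons that become C3 and the three methylenes next to it, the benzyl ether serving as a latent primary alcohol.

Step 3
Reactants: 5 (S)-1-(benzyloxy)-7-(tert-butyldimethylsilyloxy)dodec-5-yne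
Product: 6 (S)-7-(tert-butyldimethylsilyloxy)dodecan-1-ol
Conditions: H2 (1 atm), 10% Pd/C, EtOAc, rt
Reagents that add atoms: none
Why: Hydrogenation over Pd/C saturates the alkyne and hydrogenolyses the benzyl ether in the same flask (catalytic hydrogenation with O-debenzylation), while ethyl acetate as solvent keeps the silyl ether and its stereocentre intact.

Step 4
Reactants: 6 (S)-7-(tert-butyldimethylsilyloxy)dodecan-1-ol
Product: 7 (S)-7-(tert-butyldimethylsilyloxy)dodecanal
Conditions: Dess–Martin periodinane, CH2Cl2, 0 °C to rt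
Reagents that add atoms: none
Why: Dess–Martin oxidation converts the primary alcohol into the aldehyde under nearly neutral conditions, without over-oxidation and without effect on the silyl ether.

Step 5
Reactants: 7 (S)-7-(tert-butyldimethylsilyloxy)dodecanal; 8 allenylboronic acid pinacol ester
Product: 10 (4R,10S)-10-(tert-butyldimethylsilyloxy)pentadec-1-yn-4-ol, via homopropargyl borate 9 (not isolated)
Conditions: (S)-TRIP [(S)-3,3′-bis(2,4,6-triisopropylphenyl)-1,1′-binaphthyl-2,2′-diyl hydrogen phosphate] (10 mol%), 4 Å MS, toluene, −20 °C; aqueous work-up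
Reagents that add atoms: none
Why: In this chiral-phosphoric-acid-catalysed propargylation the allenylboronate adds through a closed six-membered SE2′ transition state in which the catalyst binds the boronate oxygen and the formyl hydrogen, so the (S)-catalyst should direct attack to the Si face and set the new carbinol centre (C3 of the target) as R, the distant C6′ centre exerting no influence.

Step 6
Reactants: 10 (4R,10S)-10-(tert-butyldimethylsilyloxy)pentadec-1-yn-4-ol
Product: 11 (4R,10S)-4,10-bis(tert-butyldimethylsilyloxy)pentadec-1-yne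
Conditions: TBSCl, imidazole, DMAP (cat.), DMF, rt
Reagents that add atoms: tert-butyldimethylsilyl chloride (TBSCl), CC(C)(C)[Si](C)(C)Cl
Why: Standard silylation of the homopropargylic alcohol protects the second carbinol against acylation by the acid chloride and the ketene of the next step.

Step 7
Reactants: 11 (4R,10S)-4,10-bis(tert-butyldimethylsilyloxy)pentadec-1-yne; 12 trichloroacetyl chloride
Product: 14 3-[(2R,8S)-2,8-bis(tert-butyldimethylsilyloxy)tridecyl]-4,4-dichlorocyclobut-2-en-1-one, via dichloroketene 13 (not isolated)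
Conditions: Zn–Cu couple, Et2O/DME, rt, slow addition of 12
Reagents that add atoms: none
Why: Zinc dechlorinates trichloroacetyl chloride to dichloroketene, which adds to the terminal alkyne in a thermal ketene–alkyne [2+2] cycloaddition with its carbonyl carbon bonding to the terminal CH, giving the 3-substituted 4,4-dichlorocyclobutenone, while DME ties up ZnCl2 so that the silyl ethers survive.

Step 8
Reactants: 14 3-[(2R,8S)-2,8-bis(tert-butyldimethylsilyloxy)tridecyl]-4,4-dichlorocyclobut-2-en-1-one
Product: 15 3-[(2R,8S)-2,8-bis(tert-butyldimethylsilyloxy)tridecyl]cyclobut-2-en-1-one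
Conditions: Zn dust, AcOH, TMEDA, EtOH, 0 °C to rt
Reagents that add atoms: none
Why: Zinc in buffered acetic acid reduces both C–Cl bonds next to the carbonyl through zinc enolates (reductive dehalogenation of an α,α-dichloroketone), and the TMEDA buffer suppresses acid-induced ring opening and loss of the silyl ethers.

Step 9
Reactants: 16 chloroacetaldehyde dimethyl acetal
Product: 18 methoxyethyne, via sodium methoxyethynide 17 (not isolated)
Conditions: NaNH2 (excess), liquid NH3, −33 °C; then cold saturated aq. NaCl, distil into a −78 °C trap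
Reagents that add atoms: none
Why: Sodium amide effects two eliminations (methanol, then HCl) and holds the product as its acetylide until the aqueous quench, which is the standard preparation of alkoxyethynes from chloroacetals, and the low boiling point allows distillation into a cold trap for immediate use.

Step 10
Reactants: 15 3-[(2R,8S)-2,8-bis(tert-butyldimethylsilyloxy)tridecyl]cyclobut-2-en-1-one; 18 methoxyethyne
Product: 23 3-[(2R,8S)-2,8-bis(tert-butyldimethylsilyloxy)tridecyl]-5-methoxyphenol, via vinylketene 19 (not isolated), via 4-alkenyl-3-methoxycyclobutenone 20 (not isolated), via dienylketene 21 (not isolated), via cyclohexadienone 22 (not isolated)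
Conditions: toluene, sealed tube, 80 °C, methoxyethyne in excess
Reagents that add atoms: none
Why: Thermal conrotatory four-electron opening of the strained cyclobutenone gives vinylketene 19, whose ketene C=C adds methoxyethyne in a [2+2] cycloaddition (new bonds C7–C8 and C5–C6) to give 20, which opens again to the (E)-dienylketene 21. The closest known reaction type is the Danheiser benzannulation of 3-alkylcyclobutenones with alkoxyalkynes to resorcinol monoethers. The one new ring, the benzene ring, is closed by a disrotatory six-electron electrocyclisation that joins C8 to C8a, and cyclohexadienone 22 then enolises to the phenol. No stereocentre is created, and the two existing ones are remote from the reacting π system and see only neutral thermal conditions. The selectivity needed is the orientation of the ketene–alkyne addition, which the polarisation of the ynol ether secures: its unsubstituted nucleophilic carbon bonds to the electrophilic ketene carbon C8, so the methoxy-bearing carbon becomes C6, meta to the new hydroxyl. Keeping the alkyne in excess in a sealed tube should let the cycloaddition outrun both ketene dimerisation and interception of 19 by phenol already formed.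

Step 11
Reactants: 23 3-[(2R,8S)-2,8-bis(tert-butyldimethylsilyloxy)tridecyl]-5-methoxyphenol
Product: 25 2-[(2R,8S)-2,8-bis(tert-butyldimethylsilyloxy)tridecyl]-6-hydroxy-4-methoxybenzoic acid, via magnesium salicylate 24 (not isolated)
Conditions: MeOMgOCO2Me (2 M in DMF, excess), 125 °C; then cold 1 M HCl, 0 °C
Reagents that add atoms: methyl magnesium carbonate (MeOMgOCO2Me), COC(=O)O[Mg]OC
Why: In this Kolbe–Schmitt-type carboxylation the magnesium phenoxide is carboxylated ortho to oxygen and the equilibrium is pulled over by the chelated magnesium salicylate, and of the two ortho positions C8a, para to methoxy, should be preferred over C7 between the two oxygens, as is the rule for 5-alkylresorcinols and their monoethers with this reagent.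

Step 12
Reactants: 25 2-[(2R,8S)-2,8-bis(tert-butyldimethylsilyloxy)tridecyl]-6-hydroxy-4-methoxybenzoic acid
Product: 27 (3R)-8-hydroxy-3-[(6S)-6-hydroxyundecyl]-6-methoxy-3,4-dihydro-1H-isochromen-1-one, via dihydroxy acid 26 (not isolated)
Conditions: 48% aq. HF, MeCN, 0 °C to rt; then TsOH·H2O (cat.), toluene, rt
Reagents that add atoms: none
Why: Aqueous HF cleaves both silyl ethers and the liberated δ-hydroxy acid closes to the six-membered lactone by acid-catalysed acyl–oxygen bond formation (lactonisation), which leaves the C3–O bond and hence the R configuration untouched, while the C6′ hydroxyl is too far away to compete.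

**Compound list**

1 | (S)-oct-1-yn-3-ol | CCCCC[C@H](O)C#C | starting material
2 | (S)-tert-butyldimethyl(oct-1-yn-3-yloxy)silane | CCCCC[C@H](O[Si](C)(C)C(C)(C)C)C#C | intermediate
3 | benzyl 4-bromobutyl ether | BrCCCCOCc1ccccc1 | starting material
4 | lithium acetylide of 2 (formed in situ) | CCCCC[C@H](O[Si](C)(C)C(C)(C)C)C#C[Li] | intermediate
5 | (S)-1-(benzyloxy)-7-(tert-butyldimethylsilyloxy)dodec-5-yne | CCCCC[C@H](O[Si](C)(C)C(C)(C)C)C#CCCCCOCc1ccccc1 | intermediate
6 | (S)-7-(tert-butyldimethylsilyloxy)dodecan-1-ol | CCCCC[C@H](O[Si](C)(C)C(C)(C)C)CCCCCCO | intermediate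
7 | (S)-7-(tert-butyldimethylsilyloxy)dodecanal | CCCCC[C@H](O[Si](C)(C)C(C)(C)C)CCCCCC=O | intermediate
8 | allenylboronic acid pinacol ester | C=C=CB1OC(C)(C)C(C)(C)O1 | starting material
9 | 2-{[(4R,10S)-10-(tert-butyldimethylsilyloxy)pentadec-1-yn-4-yl]oxy}-4,4,5,5-tetramethyl-1,3,2-dioxaborolane (formed in situ) | CCCCC[C@H](O[Si](C)(C)C(C)(C)C)CCCCC[C@@H](OB1OC(C)(C)C(C)(C)O1)CC#C | intermediate
10 | (4R,10S)-10-(tert-butyldimethylsilyloxy)pentadec-1-yn-4-ol | CCCCC[C@H](O[Si](C)(C)C(C)(C)C)CCCCC[C@@H](O)CC#C | intermediate
11 | (4R,10S)-4,10-bis(tert-butyldimethylsilyloxy)pentadec-1-yne | CCCCC[C@H](O[Si](C)(C)C(C)(C)C)CCCCC[C@@H](O[Si](C)(C)C(C)(C)C)CC#C | intermediate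
12 | trichloroacetyl chloride | ClC(Cl)(Cl)C(Cl)=O | starting material
13 | dichloroketene (formed in situ) | ClC(Cl)=C=O | intermediate
14 | 3-[(2R,8S)-2,8-bis(tert-butyldimethylsilyloxy)tridecyl]-4,4-dichlorocyclobut-2-en-1-one | CCCCC[C@H](O[Si](C)(C)C(C)(C)C)CCCCC[C@@H](O[Si](C)(C)C(C)(C)C)CC1=CC(=O)C1(Cl)Cl | intermediate
15 | 3-[(2R,8S)-2,8-bis(tert-butyldimethylsilyloxy)tridecyl]cyclobut-2-en-1-one | CCCCC[C@H](O[Si](C)(C)C(C)(C)C)CCCCC[C@@H](O[Si](C)(C)C(C)(C)C)CC1=CC(=O)C1 | intermediate
16 | chloroacetaldehyde dimethyl acetal | COC(CCl)OC | starting material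
17 | sodium methoxyethynide (formed in situ) | [Na+].[C-]#COC | intermediate
18 | methoxyethyne | C#COC | intermediate
19 | 3-[(2R,8S)-2,8-bis(tert-butyldimethylsilyloxy)tridecyl]buta-1,3-dien-1-one (vinylketene, formed in situ) | CCCCC[C@H](O[Si](C)(C)C(C)(C)C)CCCCC[C@@H](O[Si](C)(C)C(C)(C)C)CC(=C)C=C=O | intermediate
20 | 4-[(4R,10S)-4,10-bis(tert-butyldimethylsilyloxy)pentadec-1-en-2-yl]-3-methoxycyclobut-2-en-1-one (both epimers at the ring carbon, formed in situ) | CCCCC[C@H](O[Si](C)(C)C(C)(C)C)CCCCC[C@@H](O[Si](C)(C)C(C)(C)C)CC(=C)C1C(OC)=CC1=O | intermediate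
21 | (3E)-5-[(2R,8S)-2,8-bis(tert-butyldimethylsilyloxy)tridecyl]-3-methoxyhexa-1,3,5-trien-1-one (dienylketene, formed in situ) | CCCCC[C@H](O[Si](C)(C)C(C)(C)C)CCCCC[C@@H](O[Si](C)(C)C(C)(C)C)CC(=C)/C=C(OC)\C=C=O | intermediate
22 | 5-[(2R,8S)-2,8-bis(tert-butyldimethylsilyloxy)tridecyl]-3-methoxycyclohexa-2,4-dien-1-one (formed in situ) | CCCCC[C@H](O[Si](C)(C)C(C)(C)C)CCCCC[C@@H](O[Si](C)(C)C(C)(C)C)CC1=CC(OC)=CC(=O)C1 | intermediate
23 | 3-[(2R,8S)-2,8-bis(tert-butyldimethylsilyloxy)tridecyl]-5-methoxyphenol | CCCCC[C@H](O[Si](C)(C)C(C)(C)C)CCCCC[C@@H](O[Si](C)(C)C(C)(C)C)Cc1cc(O)cc(OC)c1 | intermediate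
24 | magnesium 2-[(2R,8S)-2,8-bis(tert-butyldimethylsilyloxy)tridecyl]-4-methoxy-6-oxidobenzoate (formed in situ) | CCCCC[C@H](O[Si](C)(C)C(C)(C)C)CCCCC[C@@H](O[Si](C)(C)C(C)(C)C)Cc1cc(OC)cc([O-])c1C(=O)[O-].[Mg+2] | intermediate
25 | 2-[(2R,8S)-2,8-bis(tert-butyldimethylsilyloxy)tridecyl]-6-hydroxy-4-methoxybenzoic acid | CCCCC[C@H](O[Si](C)(C)C(C)(C)C)CCCCC[C@@H](O[Si](C)(C)C(C)(C)C)Cc1cc(OC)cc(O)c1C(=O)O | intermediate
26 | 2-[(2R,8S)-2,8-dihydroxytridecyl]-6-hydroxy-4-methoxybenzoic acid (formed in situ) | CCCCC[C@H](O)CCCCC[C@@H](O)Cc1cc(OC)cc(O)c1C(=O)O | intermediate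
27 | (3R)-8-hydroxy-3-[(6S)-6-hydroxyundecyl]-6-methoxy-3,4-dihydro-1H-isochromen-1-one | CCCCC[C@H](O)CCCCC[C@@H]1Cc2cc(OC)cc(O)c2C(=O)O1 | target

**Step count.** Total: 12 steps. Longest linear sequence: 11 steps (steps 1–8 and 10–12); step 9 is a one-step side branch.

**Steps most likely to fail**

Step 10 (benzannulation). The vinylketene may be lost to dimerisation or to O-acylation of phenol already formed, and the volatile ynol ether may polymerise or escape before the cycloaddition takes place. The fallback gives up the pericyclic ring construction and attaches a ready-made, already differentiated resorcinol unit; it sets out from aldehyde 7 and returns at phenol 23. Methylene transfer to 7 with dimethylsulfonium methylide (Me3SI, NaH, DMSO/THF; Corey–Chaykovsky reaction) should give the terminal oxirane F1 as a mixture of epimers at the oxirane carbon. Hydrolytic kinetic resolution with (R,R)-(salen)Co(OAc) (salen = N,N′-bis(3,5-di-tert-butylsalicylidene)-1,2-cyclohexanediaminate, cobalt trivalent) and 0.55 equiv of water should, by precedent for alkyl oxiranes, leave the (R)-oxirane F2 and convert its epimer into the diol F3, which is separated. 1-(Benzyloxy)-3-bromo-5-methoxybenzene F4, made from commercial 3-bromo-5-methoxyphenol (BnBr, K2CO3, acetone), is converted into its arylmagnesium bromide (Mg, THF) and added to F2 with CuI (10 mol%) at −30 °C, opening the oxirane at its CH2 carbon to give the carbinol F5. Silylation (TBSCl, imidazole, DMF) gives the bis-silyl ether F6, and hydrogenolysis (H2, Pd/C, EtOAc) gives 23.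

Step 11 (carboxylation). Carboxylation at the hindered C8a position is reversible and may stall, the electron-rich acid may lose CO2 again on acidification, and some attack at C7 is possible. The fallback removes the regiochemical question by making the two positions next to the side chain equivalent and introducing the carboxyl through a bromide; it sets out from phenol 23 and returns at the target 27. O-Methylation of 23 (MeI, K2CO3, acetone) gives the dimethyl ether F7. NBS (MeCN, 0 °C) should brominate one of the two equivalent positions flanking the side chain, para to a methoxy group, to give the aryl bromide F8. Bromine–lithium exchange (n-BuLi, THF, −78 °C) and quenching with CO2 give the benzoic acid F9. Aqueous HF in MeCN removes both silyl groups and closes the lactone to the 6,8-dimethoxy lactone F10. BCl3 (CH2Cl2, −78 to 0 °C) should then cleave only the C8 methyl ether, which chelates boron together with the lactone carbonyl, to give 27.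

Step 5 (propargylation). Facial discrimination by the phosphoric acid may be incomplete with an unbranched aldehyde, which would leave the C3 epimer; this is remote from C6′ and would be hard to remove later. The fallback replaces catalyst control by a stoichiometric chiral allylborane and then exchanges the alkene for the alkyne; it sets out from aldehyde 7 and returns at alkyne 11. Allylboration of 7 with (−)-Ipc2B(allyl), prepared from (−)-Ipc2BOMe and allylMgBr (Et2O, −78 °C; then NaOH, H2O2), should add to the Si face and give the (R)-homoallylic alcohol F11. Silylation (TBSCl, imidazole, DMF) gives the bis-silyl ether F12. Ozonolysis (O3, CH2Cl2, −78 °C; then PPh3) gives the β-silyloxy aldehyde F13, and Ohira–Bestmann homologation (dimethyl (1-diazo-2-oxopropyl)phosphonate, K2CO3, MeOH) gives 11.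

**Further compounds**

F1 | step 10 | tert-butyldimethyl{[(6S)-11-(oxiran-2-yl)undecan-6-yl]oxy}silane (both epimers at the oxirane carbon) | CCCCC[C@H](O[Si](C)(C)C(C)(C)C)CCCCCC1CO1
F2 | step 10 | tert-butyldimethyl({(6S)-11-[(2R)-oxiran-2-yl]undecan-6-yl}oxy)silane | CCCCC[C@H](O[Si](C)(C)C(C)(C)C)CCCCC[C@@H]1CO1
F3 | step 10 | (2S,8S)-8-(tert-butyldimethylsilyloxy)tridecane-1,2-diol | CCCCC[C@H](O[Si](C)(C)C(C)(C)C)CCCCC[C@H](O)CO
F4 | step 10 | 1-(benzyloxy)-3-bromo-5-methoxybenzene | COc1cc(Br)cc(OCc2ccccc2)c1
F5 | step 10 | (2R,8S)-1-[3-(benzyloxy)-5-methoxyphenyl]-8-(tert-butyldimethylsilyloxy)tridecan-2-ol | CCCCC[C@H](O[Si](C)(C)C(C)(C)C)CCCCC[C@@H](O)Cc1cc(OC)cc(OCc2ccccc2)c1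
F6 | step 10 | 1-(benzyloxy)-3-[(2R,8S)-2,8-bis(tert-butyldimethylsilyloxy)tridecyl]-5-methoxybenzene | CCCCC[C@H](O[Si](C)(C)C(C)(C)C)CCCCC[C@@H](O[Si](C)(C)C(C)(C)C)Cc1cc(OC)cc(OCc2ccccc2)c1
F7 | step 11 | 1-[(2R,8S)-2,8-bis(tert-butyldimethylsilyloxy)tridecyl]-3,5-dimethoxybenzene | CCCCC[C@H](O[Si](C)(C)C(C)(C)C)CCCCC[C@@H](O[Si](C)(C)C(C)(C)C)Cc1cc(OC)cc(OC)c1
F8 | step 11 | 2-bromo-1-[(2R,8S)-2,8-bis(tert-butyldimethylsilyloxy)tridecyl]-3,5-dimethoxybenzene | CCCCC[C@H](O[Si](C)(C)C(C)(C)C)CCCCC[C@@H](O[Si](C)(C)C(C)(C)C)Cc1cc(OC)cc(OC)c1Br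
F9 | step 11 | 2-[(2R,8S)-2,8-bis(tert-butyldimethylsilyloxy)tridecyl]-4,6-dimethoxybenzoic acid | CCCCC[C@H](O[Si](C)(C)C(C)(C)C)CCCCC[C@@H](O[Si](C)(C)C(C)(C)C)Cc1cc(OC)cc(OC)c1C(=O)O
F10 | step 11 | (3R)-3-[(6S)-6-hydroxyundecyl]-6,8-dimethoxy-3,4-dihydro-1H-isochromen-1-one | CCCCC[C@H](O)CCCCC[C@@H]1Cc2cc(OC)cc(OC)c2C(=O)O1
F11 | step 5 | (4R,10S)-10-(tert-butyldimethylsilyloxy)pentadec-1-en-4-ol | CCCCC[C@H](O[Si](C)(C)C(C)(C)C)CCCCC[C@@H](O)CC=C
F12 | step 5 | (4R,10S)-4,10-bis(tert-butyldimethylsilyloxy)pentadec-1-ene | CCCCC[C@H](O[Si](C)(C)C(C)(C)C)CCCCC[C@@H](O[Si](C)(C)C(C)(C)C)CC=C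
F13 | step 5 | (3R,9S)-3,9-bis(tert-butyldimethylsilyloxy)tetradecanal | CCCCC[C@H](O[Si](C)(C)C(C)(C)C)CCCCC[C@@H](O[Si](C)(C)C(C)(C)C)CC=O
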